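**Strategy.** Ring C is disconnected at the O1–C8a aryl ether bond. On ring A the C5 hydroxyl and the C8 methoxy oxygen stand para to each other, so ring A is traced back to a 2-acyl-5-methoxy-1,4-benzoquinone in which C8a is the Michael terminus of two enone units at once, O=C5–C4a=C8a and O=C4–C4a=C8a. In a single operation the (S)-configured C2 hydroxyl adds to C8a and the adduct aromatises: ring C is closed, O1–C8a is made and the C5 and C8 oxygens emerge differentiated. The precursor is an open-chain acylquinone with a (3S)-3-(2,6-dimethoxyphenyl)-3-hydroxypropanoyl side chain, generated in the flask from its hydroquinone with the hydroxyl already free.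

Key step: step 8

Remark: the hydroxy-acylquinone 11 is assumed to be too electrophilic to isolate, so it is generated from hydroquinone 10 and consumed in the same flask; compounds 1 and 5 are taken as commercial.

Step 1
Reactants: 1 2,6-dimethoxybenzoyl chloride
Product: 2 ethyl 3-(2,6-dimethoxyphenyl)-3-oxopropanoate
Conditions: EtOAc (2.2 equiv), LiN(SiMe3)2 (2.3 equiv), THF, −78 °C; then 1, −78 → −30 °C; aq. NH4Cl
Reagents that add atoms: ethyl acetate, CCOC(C)=O
Why: Crossed Claisen condensation, in which the lithium enolate of ethyl acetate is C-acylated by the acid chloride and the second equivalent of enolate removes the acidic proton of the β-keto ester, so that no second acylation follows.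

Step 2
Reactants: 2 ethyl 3-(2,6-dimethoxyphenyl)-3-oxopropanoate
Product: 3 ethyl (3S)-3-(2,6-dimethoxyphenyl)-3-hydroxypropanoate
Conditions: RuCl2[(R)-BINAP] (1 mol %), H2 (40 bar), EtOH, 50 °C
Reagents that add atoms: none
Why: Noyori asymmetric hydrogenation, in which the keto ester binds ruthenium as a chelate through both carbonyl oxygens and the (R)-BINAP complex, which converts aroylacetates into (S)-3-aryl-3-hydroxypropanoates, should add hydrogen to the same ketone face here and so set the (S) carbinol centre that becomes C2.

Step 3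
Reactants: 3 ethyl (3S)-3-(2,6-dimethoxyphenyl)-3-hydroxypropanoate
Product: 4 (3S)-3-(2,6-dimethoxyphenyl)-3-hydroxy-N-methoxy-N-methylpropanamide
Conditions: MeNHOMe·HCl (1.6 equiv), iPrMgCl (4.6 equiv), THF, −20 → 0 °C; aq. NH4Cl
Reagents that add atoms: N,O-dimethylhydroxylamine hydrochloride, CNOC.Cl
Why: Weinreb amide formation by aminolysis of the ester with the chloromagnesium amide of N,O-dimethylhydroxylamine, the free hydroxyl being carried as its magnesium alkoxide and the carbinol centre left untouched.

Step 4
Reactants: 5 2-methoxybenzene-1,4-diol (methoxyhydroquinone)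
Product: 6 1,4-bis(benzyloxy)-2-methoxybenzene
Conditions: BnBr (2.3 equiv), K2CO3 (3 equiv), DMF, 20 → 50 °C, argon
Reagents that add atoms: benzyl bromide, BrCc1ccccc1
Why: Double Williamson ether synthesis on the two phenoxides, benzyl being chosen because it survives the aryllithium step and later leaves by neutral hydrogenolysis.

Step 5
Reactants: 6 1,4-bis(benzyloxy)-2-methoxybenzene
Product: 7 1,4-bis(benzyloxy)-2-bromo-5-methoxybenzene
Conditions: NBS (1.05 equiv), MeCN, 0 → 20 °C, dark
Reagents that add atoms: N-bromosuccinimide, O=C1CCC(=O)N1Br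
Why: Electrophilic aromatic bromination, directed to the one ring position that is para to the methoxy group, ortho to a benzyloxy group and not flanked by two substituents, which is the orientation 1,2,4-trialkoxybenzenes generally show.

Step 6
Reactants: 7 1,4-bis(benzyloxy)-2-bromo-5-methoxybenzene; 4 (3S)-3-(2,6-dimethoxyphenyl)-3-hydroxy-N-methoxy-N-methylpropanamide
Product: 9 (3S)-1-[2,5-bis(benzyloxy)-4-methoxyphenyl]-3-(2,6-dimethoxyphenyl)-3-hydroxypropan-1-one, via aryllithium 8 (not isolated)
Conditions: 7 (2.4 equiv), n-BuLi (2.3 equiv), THF, −78 °C, 20 min; then 4 (1.0 equiv) in THF, −78 → −20 °C; aq. NH4Cl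
Reagents that add atoms: none
Why: Bromine–lithium exchange followed by Weinreb ketone synthesis, in which one equivalent of 8 deprotonates the hydroxyl, a second adds to the amide to give a chelated tetrahedral adduct that cannot add again and collapses to the ketone only on quenching, and no bond to the carbinol carbon is involved.

Step 7
Reactants: 9 (3S)-1-[2,5-bis(benzyloxy)-4-methoxyphenyl]-3-(2,6-dimethoxyphenyl)-3-hydroxypropan-1-one
Product: 10 (3S)-1-(2,5-dihydroxy-4-methoxyphenyl)-3-(2,6-dimethoxyphenyl)-3-hydroxypropan-1-one
Conditions: H2 (1 atm), Pd/C (10 %), EtOAc, 20 °C; filtered under argon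
Reagents that add atoms: none
Why: Hydrogenolysis of the two benzyl aryl ethers over palladium, which under neutral conditions should be much faster than reduction of the hydrogen-bonded aryl ketone or cleavage of the hindered secondary benzylic C–O bond.

Step 8
Reactants: 10 (3S)-1-(2,5-dihydroxy-4-methoxyphenyl)-3-(2,6-dimethoxyphenyl)-3-hydroxypropan-1-one
Product: 12 (2S)-2-(2,6-dimethoxyphenyl)-5,8-dihydroxy-7-methoxychroman-4-one, via acylquinone 11 (not isolated)
Conditions: DDQ (1.0 equiv), CH2Cl2 (0.002 M), −78 °C, 15 min; then → 20 °C; aq. Na2S2O4 wash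
Reagents that add atoms: none
Why: DDQ should dehydrogenate the acylhydroquinone within minutes at −78 °C, so that acylquinone 11 is complete before the oxidant-free solution is warmed; the C2 hydroxyl then adds to C8a, the β-carbon shared by the enone O=C5–C4a=C8a and the aryl ketone O=C4–C4a=C8a, and the adduct tautomerises to the aromatic 5,8-hydroquinone, which removes any way back. The closest known reaction type is the conjugate addition of alcohols and other heteroatom nucleophiles to C3 of 2-acyl-1,4-benzoquinones with re-aromatisation, used here in an intramolecular (oxa-Michael) form. Ring C closes in a 6-endo-trig mode, since both carbons of the attacked C4a=C8a bond lie inside the new six-membered ring. No stereocentre is formed and the bond between C2 and its oxygen stays intact throughout, so the (S) configuration set in step 2 should be carried into 12 unchanged. The selectivity required is attack at C8a and not at C6 or C7; it is secured because C8a alone is activated by two carbonyl groups and lies within reach of the three-atom tether, whereas C6=C7 is damped as a vinylogous ester. High dilution keeps hydrogen transfer between 12 and unreacted 11 slow, and shaking with aqueous Na2S2O4 reduces back any 12 that has been dehydrogenated.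

Step 9
Reactants: 12 (2S)-2-(2,6-dimethoxyphenyl)-5,8-dihydroxy-7-methoxychroman-4-one
Product: 13 (2S)-2-(2,6-dimethoxyphenyl)-5-hydroxy-7,8-dimethoxychroman-4-one [(2S)-5-hydroxy-7,8,2',6'-tetramethoxyflavanone]
Conditions: Me3SiCHN2 (2 equiv, hexane), iPr2NEt (1 equiv), MeCN–MeOH (9:1), 20 °C, argon
Reagents that add atoms: trimethylsilyldiazomethane, C[Si](C)(C)C=[N+]=[N-]
Why: O-Methylation of a phenol by a diazoalkane (Me3SiCHN2 with methanol as a diazomethane equivalent), in which the C5 hydroxyl is held in a hydrogen bond to the C4 carbonyl and stays untouched, so that only the free C8 hydroxyl should react, and the weak amine base is not expected to open ring C or disturb C2.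

**Compound list**

1 | 2,6-dimethoxybenzoyl chloride | COc1cccc(OC)c1C(=O)Cl | starting material
2 | ethyl 3-(2,6-dimethoxyphenyl)-3-oxopropanoate | CCOC(=O)CC(=O)c1c(OC)cccc1OC | intermediate
3 | ethyl (3S)-3-(2,6-dimethoxyphenyl)-3-hydroxypropanoate | CCOC(=O)C[C@H](O)c1c(OC)cccc1OC | intermediate
4 | (3S)-3-(2,6-dimethoxyphenyl)-3-hydroxy-N-methoxy-N-methylpropanamide | CON(C)C(=O)C[C@H](O)c1c(OC)cccc1OC | intermediate
5 | 2-methoxybenzene-1,4-diol (methoxyhydroquinone) | COc1cc(O)ccc1O | starting material
6 | 1,4-bis(benzyloxy)-2-methoxybenzene | COc1cc(OCc2ccccc2)ccc1OCc1ccccc1 | intermediate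
7 | 1,4-bis(benzyloxy)-2-bromo-5-methoxybenzene | COc1cc(OCc2ccccc2)c(Br)cc1OCc1ccccc1 | intermediate
8 | [2,5-bis(benzyloxy)-4-methoxyphenyl]lithium | [Li]c1cc(OCc2ccccc2)c(OC)cc1OCc1ccccc1 | intermediate
9 | (3S)-1-[2,5-bis(benzyloxy)-4-methoxyphenyl]-3-(2,6-dimethoxyphenyl)-3-hydroxypropan-1-one | COc1cc(OCc2ccccc2)c(C(=O)C[C@H](O)c2c(OC)cccc2OC)cc1OCc1ccccc1 | intermediate
10 | (3S)-1-(2,5-dihydroxy-4-methoxyphenyl)-3-(2,6-dimethoxyphenyl)-3-hydroxypropan-1-one | COc1cc(O)c(C(=O)C[C@H](O)c2c(OC)cccc2OC)cc1O | intermediate
11 | 2-[(3S)-3-(2,6-dimethoxyphenyl)-3-hydroxypropanoyl]-5-methoxy-1,4-benzoquinone | COC1=CC(=O)C(C(=O)C[C@H](O)c2c(OC)cccc2OC)=CC1=O | intermediate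
12 | (2S)-2-(2,6-dimethoxyphenyl)-5,8-dihydroxy-7-methoxychroman-4-one | COc1cc(O)c2c(c1O)O[C@H](c1c(OC)cccc1OC)CC2=O | intermediate
13 | (2S)-2-(2,6-dimethoxyphenyl)-5-hydroxy-7,8-dimethoxychroman-4-one | COc1cc(O)c2c(c1OC)O[C@H](c1c(OC)cccc1OC)CC2=O | target

**Step count.** Total steps: 9. Longest linear sequence: 7 steps (steps 1, 2, 3, 6, 7, 8, 9); steps 4 and 5 form the side branch that supplies ring A.

**Steps most likely to fail**

1. Step 8. The hydroxyl may begin to add while DDQ is still present, so that 12 is dehydrogenated to its quinone. In that quinone the C2–O1 bond is part of an activated vinylogous ester and could ionise or ring-open, with loss of the C2 configuration. Hydrogen transfer between 12 and unconverted 11 could also stall the closure.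
   Fallback: oxidation and ring closure are separated by masking the nucleophile. The fallback sets out from 4. Silylation (TBSOTf, 2,6-lutidine, CH2Cl2, −78 → 0 °C) should give (3S)-3-[(tert-butyldimethylsilyl)oxy]-3-(2,6-dimethoxyphenyl)-N-methoxy-N-methylpropanamide F1. Commercial 1-bromo-2,4,5-trimethoxybenzene and n-BuLi (THF, −78 °C) give (2,4,5-trimethoxyphenyl)lithium F2, which adds to F1 to give (3S)-3-[(tert-butyldimethylsilyl)oxy]-3-(2,6-dimethoxyphenyl)-1-(2,4,5-trimethoxyphenyl)propan-1-one F3. Oxidative demethylation with (NH4)2Ce(NO3)6 (MeCN–H2O, 0 °C) should then give 2-[(3S)-3-[(tert-butyldimethylsilyl)oxy]-3-(2,6-dimethoxyphenyl)propanoyl]-5-methoxy-1,4-benzoquinone F4, which is purified free of oxidant. Aqueous HF in dilute MeCN at 0 °C unmasks the hydroxyl to 11, which closes to 12 with no external oxidant in the flask; the fallback comes back to the route at 12.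

2. Step 2. Turnover at the di-ortho-substituted ketone may be slow, and binding of an ortho methoxy group to ruthenium may compete with the ester chelate and lower facial selectivity. Acid-promoted solvolysis of the electron-rich benzylic alcohol in warm ethanol could also erode the enantiomeric purity.
   Fallback: resolution in place of asymmetric catalysis. The fallback sets out from 2. Reduction with NaBH4 (EtOH, 0 °C) gives racemic ethyl 3-(2,6-dimethoxyphenyl)-3-hydroxypropanoate F5. Its enantiomers are separated by preparative chromatography on a chiral stationary phase (for example amylose tris(3,5-dimethylphenylcarbamate)), and the (S)-enantiomer, to be assigned by Mosher ester analysis, is 3, where the fallback comes back to the route.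

3. Step 6. The aryllithium is partly spent on proton transfer, and acylation of the amide that carries a neighbouring lithium alkoxide may be slow. If the mixture has to be warmed, retro-aldol cleavage or dehydration of the β-alkoxide and decomposition of the ortho-benzyloxy aryllithium may compete.
   Fallback: a protect–add–unmask sequence in place of the dianion addition. The fallback sets out from 4. Silylation (Et3SiCl, imidazole, DMF, 20 °C) should give (3S)-3-(2,6-dimethoxyphenyl)-N-methoxy-N-methyl-3-[(triethylsilyl)oxy]propanamide F6. Addition of 8 (1.2 equiv, THF, −78 °C) then gives (3S)-1-[2,5-bis(benzyloxy)-4-methoxyphenyl]-3-(2,6-dimethoxyphenyl)-3-[(triethylsilyl)oxy]propan-1-one F7. HF·pyridine in THF–pyridine at 0 °C removes the silyl group and the fallback comes back to the route at 9.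

**Further compounds**

F1 | step 8 | (3S)-3-[(tert-butyldimethylsilyl)oxy]-3-(2,6-dimethoxyphenyl)-N-methoxy-N-methylpropanamide | CON(C)C(=O)C[C@H](O[Si](C)(C)C(C)(C)C)c1c(OC)cccc1OC
F2 | step 8 | (2,4,5-trimethoxyphenyl)lithium | [Li]c1cc(OC)c(OC)cc1OC
F3 | step 8 | (3S)-3-[(tert-butyldimethylsilyl)oxy]-3-(2,6-dimethoxyphenyl)-1-(2,4,5-trimethoxyphenyl)propan-1-one | COc1cc(OC)c(C(=O)C[C@H](O[Si](C)(C)C(C)(C)C)c2c(OC)cccc2OC)cc1OC
F4 | step 8 | 2-[(3S)-3-[(tert-butyldimethylsilyl)oxy]-3-(2,6-dimethoxyphenyl)propanoyl]-5-methoxy-1,4-benzoquinone | COC1=CC(=O)C(C(=O)C[C@H](O[Si](C)(C)C(C)(C)C)c2c(OC)cccc2OC)=CC1=O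
F5 | step 2 | racemic ethyl 3-(2,6-dimethoxyphenyl)-3-hydroxypropanoate | CCOC(=O)CC(O)c1c(OC)cccc1OC
F6 | step 6 | (3S)-3-(2,6-dimethoxyphenyl)-N-methoxy-N-methyl-3-[(triethylsilyl)oxy]propanamide | CON(C)C(=O)C[C@H](O[Si](CC)(CC)CC)c1c(OC)cccc1OC
F7 | step 6 | (3S)-1-[2,5-bis(benzyloxy)-4-methoxyphenyl]-3-(2,6-dimethoxyphenyl)-3-[(triethylsilyl)oxy]propan-1-one | COc1cc(OCc2ccccc2)c(C(=O)C[C@H](O[Si](CC)(CC)CC)c2c(OC)cccc2OC)cc1OCc1ccccc1
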